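If J starts chains slowly, each chain's length depends on how long it has been growing, so I begin with the time scale of that growth.

| flask | D | J | remark | time |
|---|---|---|---|---|
| grey | 3 M | 72 mM | run made earlier |  |
| west | 3.0 M | 48 mM |  | 4.0 min |
| south | 3.0 M | 48 mM |  | 2.5 min |

grey run (percent of the D charged)

| time / s | Z / % | D / % |
|---|---|---|
| 10.0 | 3.1 | 98.3 |
| 12.0 | 0 | 98.2 |
| 20.0 | 1.6 | 97.1 |
| 30.0 | 3.0 | 97.1 |
| 50.0 | 8.2 | 89.1 |
| 80.0 | 15.8 | 80.8 |

(each reading ± 1 percentage point)

1. which of the two ends with the longer chains by the average number of monomer units in a chain (chains begun, living or dead) ("neither" if they lie within 10 %) (west / south / neither)
2. average number of monomer units in a chain (chains begun, living or dead) at the end, west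
3. average number of monomer units in a chain (chains begun, living or dead) at the end, south

- the average divides the monomer in chains by the number of chains begun, living and dead together
- on the list of suspects stand: D + J -> L + Z; D + L -> Z + L; D -> G; D -> X
- the earlier runs do not show the number of chains; that part of a forecast is a guess
- no earlier run changes the charge of J; that part of a forecast is a guess

In the grey run Z at first climbs with the square of the time, as it does when the number of growing ends rises steadily. Z divided by that square stands at 0.753 of its earlier value between 50.0 s and 80.0 s, while D is down to 80.8 %. That fall is about the size D's own decline brings, so I see no sign of J running down.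

From the last reading I define the one-for-one time, the time by which the molar amount of Z would equal the J charged, with D and J held at their charges: 31.2 s. It contains no J, since Z and the J charge scale together. For west it puts Z at 23.7 % at half time.

Next I need the chains. J has a pseudo-first-order lifetime under D, which I guess at 160 s, twice the grey span. Chains then grow as J charged times time over lifetime, and J cancels: length is time times lifetime over the square of the one-for-one time. That gives 39.5 for west and 24.7 for south.

The lifetime is the weak link: the grey readings show the product of starting and growing, not the split. So I commit to these lengths as rough estimates and lean on what the lifetime cancels from, the ratio of the two lengths, which is the ratio of times, 1.60, a little less once D falls. West runs for a longer time than south, so I expect west to end with the longer chains.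

The forecast says west, with 23 and 14.5, reading “slow initiation, with a J lifetime of about 40 s”. Its length for west lies below mine.

The flasks give 81.2 for west and 59.5 for south.

    D + J → L + Z (k = 0.00110 /M/s)
    D + L → Z + L, rate k2*[L]*[D] (k = 0.290 /M/s)
    D → G (k = 4.60 × 10⁻⁴ /s)
    D → X (k = 5.70 × 10⁻⁵ /s)

West's J still stands at 70.5 % of its charge at 2.00 min, which reforges its average lifetime under the falling D to 343 s. The rule with that lifetime gives 42.4 for that moment, against 49.7 from Z over L in west. The gap between the flasks comes from the difference in time: south given west's time goes from 59.5 to 81.2. The rule holds no J, so it puts the neighbour of west charged with 0.029 M of J level with west, and that neighbour reaches 90.6 at 4.00 min.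

Readings and results are calculated from invented constants, and the scatter is random.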